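The route rests on one disconnection, the C2–C3 bond of the dihydrofuran ring. Atoms O3, C3, C2 and the isopropenyl group make up a homoallylic alcohol, and C2 is at the same time the carbon bound to O1 of the five-membered ring fused to the benzene ring. This is the pattern left when a γ-aryloxyallyl metal adds to a neighbouring formyl group. The key step isomerises an O-(2-methylallyl) salicylaldehyde under acridinium photoredox and chiral chromium catalysis, which closes the ring and sets the cis C2/C3 pair in one operation. Its precursor is a benzaldehyde with the 2-methylallyl ether at C2, a silyl-protected hydroxyl at C4 and a bromine at C5, the later acetyl group.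

Key step: step 3

Assumption: which antipode of the bis(oxazoline) leads to the (2S,3S) series cannot be told with certainty on paper; L1 below denotes 2,2'-(cyclopropane-1,1-diyl)bis[cis-3a,8a-dihydro-8H-indeno[1,2-d][1,3]oxazole], and its sense of induction is to be established in a pilot run.

Step 1
Reactants: 1 5-bromo-2,4-dihydroxybenzaldehyde
Product: 2 5-bromo-4-[(tert-butyldimethylsilyl)oxy]-2-hydroxybenzaldehyde
Conditions: TBSCl (1.05 equiv), imidazole (2 equiv), CH2Cl2, 0 °C
Reagents that add atoms: tert-butyldimethylsilyl chloride, CC(C)(C)[Si](C)(C)Cl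
Why: Chemoselective O-silylation of a phenol, in which the 2-hydroxyl is held in a hydrogen bond to the formyl oxygen and is the poorer nucleophile, whereas the 4-hydroxyl, para to the formyl group and next to bromine, is the more acidic one and should be silylated first by one equivalent of TBSCl.

Step 2
Reactants: 2 5-bromo-4-[(tert-butyldimethylsilyl)oxy]-2-hydroxybenzaldehyde; 3 2-methylprop-2-en-1-ol
Product: 4 5-bromo-4-[(tert-butyldimethylsilyl)oxy]-2-[(2-methylprop-2-en-1-yl)oxy]benzaldehyde
Conditions: PPh3 (1.3 equiv), DIAD (1.3 equiv), THF, 0 °C to rt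
Reagents that add atoms: none
Why: Mitsunobu etherification, in which the acidic formyl-conjugated phenol protonates the PPh3/DIAD betaine and its phenoxide displaces the oxyphosphonium of the primary allylic alcohol (SN2 and SN2' attack lead to the same ether here) under neutral conditions that spare the aryl silyl ether and the aldehyde.

Step 3
Reactants: 4 5-bromo-4-[(tert-butyldimethylsilyl)oxy]-2-[(2-methylprop-2-en-1-yl)oxy]benzaldehyde
Product: 5 (2S,3S)-5-bromo-6-[(tert-butyldimethylsilyl)oxy]-2-(prop-1-en-2-yl)-2,3-dihydro-1-benzofuran-3-ol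
Conditions: 9-mesityl-10-methylacridinium perchlorate (5 mol %), CrCl3(THF)3 (10 mol %), bis(oxazoline) L1 (12 mol %, antipode chosen for the (2S,3S) series), 2,6-lutidine (10 mol %), CH2Cl2 (0.02 M), 430 nm LEDs, rt, argon
Reagents that add atoms: none
Why: Proposed new method: the excited acridinium should remove one electron from the dialkoxyarene of 4, the radical cation should lose a proton from O–CH2 (shuttled by 2,6-lutidine), and the 1-aryloxy-2-methylallyl radical should be caught at its CH2 end by divalent chromium, itself made from CrCl3(THF)3 by the acridinyl radical, to give a trivalent γ-aryloxyallylchromium that adds through its oxygen-bearing carbon to the neighbouring formyl group, after which protonolysis of the chromium alkoxide closes both catalytic cycles and the net change is a redox-neutral isomerisation of 4 into 5 without any stoichiometric reagent. The closest known reaction types are the intermolecular enantioselective allylation of aldehydes by alkenes through allylic C–H cleavage under acridinium and chiral chromium catalysis and the intramolecular Nozaki–Hiyama allylation of aldehydes by allyl halides; neither has been run on an allyl aryl ether tethered to its aldehyde. The dihydrofuran ring closes by a 5-exo-trig attack of C2 on the formyl carbon, inside a six-membered cyclic array made up of chromium, the former carbonyl oxygen, C3, C2, the central allyl carbon and the allyl CH2, which shares the forming C2–C3 bond with the new ring. C3 is set by the bis(oxazoline) on chromium, which decides the face of the aldehyde that is attacked, and C2 follows from C3, because a benzo-fused five-membered ring keeps the torsion C3a–C3–C2–O1 small, so the six-membered array can only close if the oxygen on C3 and the central allyl carbon on C2 sit on the same face, which is the cis relation of hydroxyl and isopropenyl. The step needs C–H cleavage at O–CH2 and not at CH3, which the substrate secures because only the O–CH2 hydrogens are conjugated with the oxidised aryl ether while the isolated 1,1-disubstituted alkene is too hard to oxidise; it needs γ- and not α-attack, secured by the five- against a seven-membered ring; and it needs the C5 bromide to stay, which it should because divalent chromium does not insert into aryl bromides without nickel.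

Step 4
Reactants: 5 (2S,3S)-5-bromo-6-[(tert-butyldimethylsilyl)oxy]-2-(prop-1-en-2-yl)-2,3-dihydro-1-benzofuran-3-ol; 6 tributyl(1-ethoxyethenyl)stannane
Product: 8 1-[(2S,3S)-6-[(tert-butyldimethylsilyl)oxy]-3-hydroxy-2-(prop-1-en-2-yl)-2,3-dihydro-1-benzofuran-5-yl]ethan-1-one, via enol ether 7 (not isolated)
Conditions: Pd(PPh3)4 (5 mol %), toluene, 100 °C; then 0.1 M aq HCl, THF, 0 °C
Reagents that add atoms: water, O
Why: Stille coupling of the aryl bromide with the α-ethoxyvinylstannane by zerovalent palladium followed by hydrolysis of the aryl enol ether, which is protonated far faster than the benzylic alcohol ionises, so that dilute acid at 0 °C should unmask the methyl ketone without touching C2 or C3.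

Step 5
Reactants: 9 methyl but-2-ynoate
Product: 11 methyl (2Z)-2-(hydroxymethyl)but-2-enoate, via vinylalane 10 (not isolated)
Conditions: i-Bu2AlH (1.1 equiv), NMO (1.1 equiv), THF, 0 °C; then CH2O (gas from cracked paraformaldehyde), 0 °C; aq potassium sodium tartrate
Reagents that add atoms: formaldehyde, C=O
Why: Vinylalumination, in which hydride from NMO-moderated i-Bu2AlH adds in conjugate fashion to C3 and aluminium ends at C2 on the same side of the double bond, and the α-aluminated enoate then adds to formaldehyde with retention at 0 °C, which places CH3 cis to the ester (Z) before the aluminium species can equilibrate.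

Step 6
Reactants: 11 methyl (2Z)-2-(hydroxymethyl)but-2-enoate
Product: 12 (2Z)-2-(hydroxymethyl)but-2-enoic acid
Conditions: LiOH·H2O (1.5 equiv), THF/H2O, 0 °C to rt; then 1 M HCl
Reagents that add atoms: lithium hydroxide, [Li+].[OH-]
Why: Saponification of a methyl ester with LiOH at or below room temperature, where hydroxide attacks the ester carbonyl and should not add reversibly to the trisubstituted, β-methyl-shielded double bond, so the Z geometry should be kept.

Step 7
Reactants: 12 (2Z)-2-(hydroxymethyl)but-2-enoic acid
Product: 14 (2Z)-2-[(acetyloxy)methyl]but-2-enoic acid, via mixed anhydride 13 (not isolated)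
Conditions: Ac2O (2.5 equiv), pyridine, 0 °C to rt; then H2O
Reagents that add atoms: acetic anhydride, CC(=O)OC(C)=O
Why: O-Acetylation of the primary allylic alcohol with Ac2O in pyridine, during which the carboxyl group is carried as its mixed acetic anhydride that pyridine and water attack at the unhindered acetyl carbonyl on work-up, so the acid should come back with its own oxygen atoms and without passing through an acylpyridinium of the enoic acid that could scramble the double bond.

Step 8
Reactants: 8 1-[(2S,3S)-6-[(tert-butyldimethylsilyl)oxy]-3-hydroxy-2-(prop-1-en-2-yl)-2,3-dihydro-1-benzofuran-5-yl]ethan-1-one; 14 (2Z)-2-[(acetyloxy)methyl]but-2-enoic acid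
Product: 16 (2S,3S)-5-acetyl-6-[(tert-butyldimethylsilyl)oxy]-2-(prop-1-en-2-yl)-2,3-dihydro-1-benzofuran-3-yl (2Z)-2-[(acetyloxy)methyl]but-2-enoate, via mixed anhydride 15 (not isolated)
Conditions: 14 (1.5 equiv), 2,4,6-trichlorobenzoyl chloride (1.5 equiv), Et3N (3 equiv), toluene, rt; then 8, 70 °C
Reagents that add atoms: none
Why: Yamaguchi esterification, in which the acid is turned into its mixed anhydride with 2,4,6-trichlorobenzoyl chloride, whose own carbonyl is shielded by two ortho chlorines, and the secondary alcohol is acylated at the enoyl carbonyl on warming without DMAP, the absence of a nucleophilic catalyst being what should protect the Z double bond and the allylic acetate from addition–elimination, while acylation at oxygen leaves the C3 configuration as set.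

Step 9
Reactants: 16 (2S,3S)-5-acetyl-6-[(tert-butyldimethylsilyl)oxy]-2-(prop-1-en-2-yl)-2,3-dihydro-1-benzofuran-3-yl (2Z)-2-[(acetyloxy)methyl]but-2-enoate
Product: 17 (2S,3S)-5-acetyl-6-hydroxy-2-(prop-1-en-2-yl)-2,3-dihydro-1-benzofuran-3-yl (2Z)-2-[(acetyloxy)methyl]but-2-enoate
Conditions: HF·pyridine, pyridine, THF, 0 °C to rt
Reagents that add atoms: none
Why: Fluoride-induced cleavage of the aryl silyl ether with pyridine-buffered HF, a weakly acidic medium in which the phenol is released in its neutral form, so that neither of the two esters should be cleaved nor the acyloxy group on C3, para-related to the new hydroxyl through C3a, be expelled by way of a quinone methide.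

Compound list
1 | 5-bromo-2,4-dihydroxybenzaldehyde | O=Cc1cc(Br)c(O)cc1O | starting material
2 | 5-bromo-4-[(tert-butyldimethylsilyl)oxy]-2-hydroxybenzaldehyde | O=Cc1cc(Br)c(O[Si](C)(C)C(C)(C)C)cc1O | intermediate
3 | 2-methylprop-2-en-1-ol | C=C(C)CO | starting material
4 | 5-bromo-4-[(tert-butyldimethylsilyl)oxy]-2-[(2-methylprop-2-en-1-yl)oxy]benzaldehyde | C=C(C)COc1cc(O[Si](C)(C)C(C)(C)C)c(Br)cc1C=O | intermediate
5 | (2S,3S)-5-bromo-6-[(tert-butyldimethylsilyl)oxy]-2-(prop-1-en-2-yl)-2,3-dihydro-1-benzofuran-3-ol (hydroxyl and isopropenyl cis) | C=C(C)[C@@H]1Oc2cc(O[Si](C)(C)C(C)(C)C)c(Br)cc2[C@@H]1O | intermediate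
6 | tributyl(1-ethoxyethenyl)stannane | CCCC[Sn](CCCC)(CCCC)C(=C)OCC | starting material
7 | (2S,3S)-6-[(tert-butyldimethylsilyl)oxy]-5-(1-ethoxyethenyl)-2-(prop-1-en-2-yl)-2,3-dihydro-1-benzofuran-3-ol | C=C(C)[C@@H]1Oc2cc(O[Si](C)(C)C(C)(C)C)c(C(=C)OCC)cc2[C@@H]1O | intermediate
8 | 1-[(2S,3S)-6-[(tert-butyldimethylsilyl)oxy]-3-hydroxy-2-(prop-1-en-2-yl)-2,3-dihydro-1-benzofuran-5-yl]ethan-1-one | C=C(C)[C@@H]1Oc2cc(O[Si](C)(C)C(C)(C)C)c(C(C)=O)cc2[C@@H]1O | intermediate
9 | methyl but-2-ynoate | CC#CC(=O)OC | starting material
10 | methyl (2E)-2-[bis(2-methylpropyl)alumanyl]but-2-enoate (aluminium on C2, CH3 cis to the ester; NMO-coordinated in solution) | C/C=C(/[Al](CC(C)C)CC(C)C)C(=O)OC | intermediate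
11 | methyl (2Z)-2-(hydroxymethyl)but-2-enoate | C/C=C(/CO)C(=O)OC | intermediate
12 | (2Z)-2-(hydroxymethyl)but-2-enoic acid | C/C=C(/CO)C(=O)O | intermediate
13 | acetic (2Z)-2-[(acetyloxy)methyl]but-2-enoic anhydride | C/C=C(/COC(C)=O)C(=O)OC(C)=O | intermediate
14 | (2Z)-2-[(acetyloxy)methyl]but-2-enoic acid | C/C=C(/COC(C)=O)C(=O)O | intermediate
15 | (2Z)-2-[(acetyloxy)methyl]but-2-enoic 2,4,6-trichlorobenzoic anhydride | C/C=C(/COC(C)=O)C(=O)OC(=O)c1c(Cl)cc(Cl)cc1Cl | intermediate
16 | (2S,3S)-5-acetyl-6-[(tert-butyldimethylsilyl)oxy]-2-(prop-1-en-2-yl)-2,3-dihydro-1-benzofuran-3-yl (2Z)-2-[(acetyloxy)methyl]but-2-enoate | C=C(C)[C@@H]1Oc2cc(O[Si](C)(C)C(C)(C)C)c(C(C)=O)cc2[C@@H]1OC(=O)/C(=C\C)COC(C)=O | intermediate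
17 | (2S,3S)-5-acetyl-6-hydroxy-2-(prop-1-en-2-yl)-2,3-dihydro-1-benzofuran-3-yl (2Z)-2-[(acetyloxy)methyl]but-2-enoate | C=C(C)[C@@H]1Oc2cc(O)c(C(C)=O)cc2[C@@H]1OC(=O)/C(=C\C)COC(C)=O | target

Total step count: 9.
Longest linear sequence: 6 steps (steps 1, 2, 3, 4, 8 and 9, from 1 to 17); steps 5 to 7 form the three-step side branch to acid 14.

Steps most likely to fail

Step 3 (proposed new method). Return electron transfer may outrun proton loss, so that no allyl radical forms. The product, a better electron donor than 4, may be re-oxidised. Facial discrimination at the aldehyde may be insufficient. Acid set free in the medium may ionise the benzylic C3–O bond, with epimerisation or loss of water towards the benzofuran. The fallback uses known chemistry, sets out from 4 and comes back at 5. Irradiation of 4 at 350 nm in degassed benzene should start the Norrish–Yang photocyclisation known for 2-alkoxybenzaldehydes, in which the excited formyl group abstracts an O–CH2 hydrogen and the 1,5-biradical closes. This should give racemic cis-5-bromo-6-[(tert-butyldimethylsilyl)oxy]-2-(prop-1-en-2-yl)-2,3-dihydro-1-benzofuran-3-ol F1 beside racemic trans-5-bromo-6-[(tert-butyldimethylsilyl)oxy]-2-(prop-1-en-2-yl)-2,3-dihydro-1-benzofuran-3-ol F2, which is removed by chromatography. An acylative kinetic resolution of F1 follows, with isobutyric anhydride and i-Pr2NEt in CHCl3 at 0 °C and 2-phenyl-2,3-dihydroimidazo[2,1-b][1,3]benzothiazole (benzotetramisole) as catalyst, in the antipode that acylates the (2R,3R) alcohol. It should turn the unwanted enantiomer into (2R,3R)-5-bromo-6-[(tert-butyldimethylsilyl)oxy]-2-(prop-1-en-2-yl)-2,3-dihydro-1-benzofuran-3-yl 2-methylpropanoate F3 and leave 5, which is separated and carried into step 4.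

Step 8. The activated acyl species may lose its Z geometry by reversible conjugate addition of chloride or amine. The allylic acetate may be displaced. Acylation of the hindered cis alcohol may be slow enough at 70 °C for ionisation at C3 to compete. The fallback sets out from 5, 6 and 14 and comes back at 16; it moves the acylation ahead of the unmasking of the ketone and activates the alcohol instead of relying on heat. The Stille coupling of step 4 is worked up without acid, on silica deactivated with Et3N, so that enol ether 7 is isolated. Acid 14 is dehydrated with DCC (0.5 equiv, CH2Cl2, 0 °C), a method that needs no nucleophilic catalyst, to (2Z)-2-[(acetyloxy)methyl]but-2-enoic anhydride F4. The lithium alkoxide of 7 (LiN(SiMe3)2, THF, −78 °C), which carries no enolisable ketone at this stage, should be acylated by F4 at low temperature to (2S,3S)-6-[(tert-butyldimethylsilyl)oxy]-5-(1-ethoxyethenyl)-2-(prop-1-en-2-yl)-2,3-dihydro-1-benzofuran-3-yl (2Z)-2-[(acetyloxy)methyl]but-2-enoate F5. 0.1 M aq HCl in THF at 0 °C then hydrolyses the enol ether to give 16.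

Step 4. Oxidative addition of zerovalent palladium to the electron-rich C–Br bond flanked by the silyl ether may be slow, so that prolonged heating leads to protodebromination or decomposition. The acid used for the enol ether hydrolysis may ionise the benzylic alcohol. The fallback sets out from 5 and comes back at 8, replacing the palladium coupling by halogen–metal exchange. n-BuLi (2.1 equiv, THF, −78 °C) should first deprotonate the hydroxyl and then exchange bromine for lithium, giving lithium (2S,3S)-6-[(tert-butyldimethylsilyl)oxy]-5-lithio-2-(prop-1-en-2-yl)-2,3-dihydro-1-benzofuran-3-olate F6. F6 is acetylated at −78 °C with N-methoxy-N-methylacetamide and quenched cold with aq NH4Cl, before the silyl group can migrate from oxygen to the lithiated carbon, to give 8 directly.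

Further compounds
F1 | step 3 | racemic cis-5-bromo-6-[(tert-butyldimethylsilyl)oxy]-2-(prop-1-en-2-yl)-2,3-dihydro-1-benzofuran-3-ol | C=C(C)[C@@H]1Oc2cc(O[Si](C)(C)C(C)(C)C)c(Br)cc2[C@@H]1O.C=C(C)[C@H]1Oc2cc(O[Si](C)(C)C(C)(C)C)c(Br)cc2[C@H]1O
F2 | step 3 | racemic trans-5-bromo-6-[(tert-butyldimethylsilyl)oxy]-2-(prop-1-en-2-yl)-2,3-dihydro-1-benzofuran-3-ol | C=C(C)[C@@H]1Oc2cc(O[Si](C)(C)C(C)(C)C)c(Br)cc2[C@H]1O.C=C(C)[C@H]1Oc2cc(O[Si](C)(C)C(C)(C)C)c(Br)cc2[C@@H]1O
F3 | step 3 | (2R,3R)-5-bromo-6-[(tert-butyldimethylsilyl)oxy]-2-(prop-1-en-2-yl)-2,3-dihydro-1-benzofuran-3-yl 2-methylpropanoate | C=C(C)[C@H]1Oc2cc(O[Si](C)(C)C(C)(C)C)c(Br)cc2[C@H]1OC(=O)C(C)C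
F4 | step 8 | (2Z)-2-[(acetyloxy)methyl]but-2-enoic anhydride | C/C=C(/COC(C)=O)C(=O)OC(=O)/C(=C\C)COC(C)=O
F5 | step 8 | (2S,3S)-6-[(tert-butyldimethylsilyl)oxy]-5-(1-ethoxyethenyl)-2-(prop-1-en-2-yl)-2,3-dihydro-1-benzofuran-3-yl (2Z)-2-[(acetyloxy)methyl]but-2-enoate | C=C(C)[C@@H]1Oc2cc(O[Si](C)(C)C(C)(C)C)c(C(=C)OCC)cc2[C@@H]1OC(=O)/C(=C\C)COC(C)=O
F6 | step 4 | lithium (2S,3S)-6-[(tert-butyldimethylsilyl)oxy]-5-lithio-2-(prop-1-en-2-yl)-2,3-dihydro-1-benzofuran-3-olate | C=C(C)[C@@H]1Oc2cc(O[Si](C)(C)C(C)(C)C)c([Li])cc2[C@@H]1O[Li]
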